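**Retrosynthetic overview**
1. Feature: the only ring is the cyclohexane C5–C6–C7–C8–C9–C10. Its quaternary C10 bears methyl C14, the vinyl group C1=C2 and the ring methylene C9. With a C8=C9 double bond in place, C9 is the inner carbon of a second vinyl group, so C10 can be carried as an achiral methyl-divinyl carbon that becomes stereogenic only on ring closure.
2. Endgame disconnections: silyl and tert-butyl groups; C15–OH (allylic hydroxylation of the C5 isopropenyl group); O8 ester (side-chain acid from dimethyl (R)-malate); C13 methylene (Mannich/elimination at C11); C8–OH (reduction of a C8 ketone).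
3. Key disconnection: the C8 ketone is the hydrolysed form of a cyclic silyl enol ether. Its C8=C9 bond is opened to an acyclic silyl enol ether with two diastereotopic vinyl groups on C10. Group-selective ring-closing metathesis is the only ring-forming event.
4. The acyclic precursor comes from a methyl ketone, made from the anti, Felkin aldol adduct (C6–C7) of a succinic thioester and an α-isopropenyl aldehyde. The aldehyde comes from an enantioselective Ireland–Claisen rearrangement (C5–C10) of a 3-methylpentadienyl ester.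

Key step: step 11

**Remarks**
- Numbering: elemane numbering is used throughout. C5 bears C4(=C3H2)C15, and C7 bears C11(=C13H2)C12. "13-nor" means that C13 is still missing.
- Faces: in the target the C10 vinyl, O6, the C7 arm and O8 lie on one ring face, and C14 and the C5 arm lie on the other. O6 and the C7 arm are therefore cis on the ring, which corresponds to an anti aldol relation along C5–C6–C7–C8.
- Design: the C5 arm is carried as the isopropenyl group itself, not as a protected tertiary carbinol. It has no productive ring-closing partner, it leaves C10 as the clearly larger substituent for Felkin control, and no dehydration is needed.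
- Assumption: the (S,S) boron controller of step 3 is written as the antipode that gives the drawn product; the biphenolate enantiomer of step 11 (both are available) is chosen to give 20. The sense of induction on these new substrates is read from the first run, and in step 3 the equally available mirror-image reagent is taken if it is opposite.

**Route**

Step 1
Reactants: 1 (Z)-3-methylpent-2-en-4-yn-1-ol
Product: 2 (Z)-3-methylpenta-2,4-dien-1-ol
Conditions: H2 (1 atm, stopped at 1 equiv), 5% Pd/CaCO3 poisoned with Pb(OAc)2, quinoline, EtOAc/hexane, 0 °C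
Reagents that add atoms: none
Why: Partial hydrogenation of a terminal alkyne over lead-poisoned palladium should stop at the vinyl group because the alkyne binds far more strongly than the diene; no stereocentre is formed.

Step 2
Reactants: 2 (Z)-3-methylpenta-2,4-dien-1-ol; 3 3-methylbut-3-enoic acid
Product: 4 (Z)-3-methylpenta-2,4-dien-1-yl 3-methylbut-3-enoate
Conditions: DCC, DMAP (5 mol %), CH2Cl2, 0 °C
Reagents that add atoms: none
Why: Steglich esterification; the low DMAP loading and low temperature keep the β,γ-double bond of the acid out of conjugation.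

Step 3
Reactants: 4 (Z)-3-methylpenta-2,4-dien-1-yl 3-methylbut-3-enoate
Product: 7 (2R)-3-ethenyl-3-methyl-2-(prop-1-en-2-yl)pent-4-enoic acid, via boron ketene acetal 5 (not isolated), via acyloxyborane 6 (not isolated)
Conditions: (4S,5S)-2-bromo-4,5-diphenyl-1,3-bis[3,5-(CF3)2C6H3SO2]-1,3,2-diazaborolidine (made from the bis-sulfonamide and BBr3, CH2Cl2, then evacuated), Et3N, toluene/hexane, −78 °C, then −20 → 4 °C; H2O
Reagents that add atoms: none
Why: Enantioselective boron-enolate Ireland–Claisen rearrangement: soft enolisation of the doubly activated C5 methylene gives the E(O) dienolate 5, the chair [3,3] shift joins C5 to the fully substituted diene carbon and turns the former C–O terminus into a second vinyl group, so C10 is an achiral methyl-divinyl carbon and the only stereocentre, C5, is set by the enolate face that the C2-symmetric bis-sulfonamide on boron leaves open.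

Step 4
Reactants: 7 (2R)-3-ethenyl-3-methyl-2-(prop-1-en-2-yl)pent-4-enoic acid
Product: 8 (2R)-3-ethenyl-3-methyl-2-(prop-1-en-2-yl)pent-4-en-1-ol
Conditions: LiAlH4, Et2O, 0 °C → rt; then H2O
Reagents that add atoms: none
Why: Hydride reduction of the acid proceeds through its carboxylate, which cannot enolise, so C5 and the three alkenes are left untouched.

Step 5
Reactants: 8 (2R)-3-ethenyl-3-methyl-2-(prop-1-en-2-yl)pent-4-en-1-ol
Product: 9 (2R)-3-ethenyl-3-methyl-2-(prop-1-en-2-yl)pent-4-enal
Conditions: Dess–Martin periodinane, NaHCO3, CH2Cl2, 0 °C; used at once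
Reagents that add atoms: none
Why: Dess–Martin oxidation runs without amine base, which limits enolisation of the β,γ-unsaturated aldehyde (loss of C5 configuration or shift of the isopropenyl double bond into conjugation).

Step 6
Reactants: 10 4-tert-butoxy-4-oxobutanoic acid; 11 2-methylpropane-2-thiol
Product: 12 tert-butyl 4-(tert-butylsulfanyl)-4-oxobutanoate
Conditions: DCC, DMAP (10 mol %), CH2Cl2, 0 °C → rt
Reagents that add atoms: none
Why: Steglich-type thioesterification differentiates the two succinate carbonyls, giving one that is easily enolised and later convertible to a ketone and one that is inert.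

Step 7
Reactants: 12 tert-butyl 4-(tert-butylsulfanyl)-4-oxobutanoate; 9 (2R)-3-ethenyl-3-methyl-2-(prop-1-en-2-yl)pent-4-enal
Product: 15 S-tert-butyl (2S,3S,4R)-2-(2-tert-butoxy-2-oxoethyl)-5-ethenyl-3-hydroxy-5-methyl-4-(prop-1-en-2-yl)hept-6-enethioate, via boron enolate 13 (not isolated), via boron aldolate 14 (not isolated)
Conditions: (c-C6H11)2BOTf, Et3N, CH2Cl2, −78 → 0 °C; 9, −78 → −20 °C; pH 7 buffer, MeOH, 30% H2O2, 0 °C
Reagents that add atoms: none
Why: Boron-mediated anti aldol reaction: the bulky borane/Et3N pair enolises only the thioester to the E(O) enolate 13, its Zimmerman–Traxler chair sets the C6/C7 anti relation, and Felkin–Anh attack anti to the quaternary C10 substituent of 9 (isopropenyl as the medium group), the sense that E enolates reinforce, sets C6 relative to C5.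

Step 8
Reactants: 15 anti aldol adduct
Product: 16 S-tert-butyl (2S,3S,4R)-2-(2-tert-butoxy-2-oxoethyl)-3-[(tert-butyldimethylsilyl)oxy]-5-ethenyl-5-methyl-4-(prop-1-en-2-yl)hept-6-enethioate
Conditions: TBSOTf, 2,6-lutidine, CH2Cl2, −78 → 0 °C
Reagents that add atoms: tert-butyldimethylsilyl triflate, CC(C)(C)[Si](C)(C)OS(=O)(=O)C(F)(F)F
Why: Silyl triflate silylation reaches the hindered C6 alcohol, the non-nucleophilic base avoids retro-aldol cleavage, and the tert-butyl ester survives at this temperature.

Step 9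
Reactants: 16 silylated thioester
Product: 17 tert-butyl (3S,4S,5R)-3-acetyl-4-[(tert-butyldimethylsilyl)oxy]-6-ethenyl-6-methyl-5-(prop-1-en-2-yl)oct-7-enoate
Conditions: Me2CuLi (from MeLi and CuI), Et2O, −78 → −10 °C; aq. NH4Cl
Reagents that add atoms: lithium dimethylcuprate, [Li+].C[Cu-]C
Why: Acyl substitution of a thioester by a Gilman cuprate stops at the methyl ketone, ignores the tert-butyl ester, and is too weakly basic to enolise toward C7.

Step 10
Reactants: 17 methyl ketone
Product: 19 tert-butyl (3S,4S,5R)-4-[(tert-butyldimethylsilyl)oxy]-3-{1-[(tert-butyldimethylsilyl)oxy]ethenyl}-6-ethenyl-6-methyl-5-(prop-1-en-2-yl)oct-7-enoate, via potassium enolate 18 (not isolated)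
Conditions: KN(SiMe3)2 (1.1 equiv), TBSCl, THF, −78 → −20 °C; Et3N-deactivated silica
Reagents that add atoms: tert-butyldimethylsilyl chloride, CC(C)(C)[Si](C)(C)Cl
Why: Kinetic enolate formation and O-silylation: the hindered base takes a proton from the unhindered methyl group rather than from the tertiary C7–H or the less acidic C11–H2, so C7 keeps its configuration and the C6 silyloxy group is not eliminated.

Step 11
Reactants: 19 acyclic silyl enol ether with the methyl-divinyl carbon
Product: 20 tert-butyl (5R,6S,7S,10R)-6,8-bis[(tert-butyldimethylsilyl)oxy]-13-norelema-1,3,8-trien-12-oate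
Conditions: Mo(N-2,6-iPr2C6H3)(CHCMe2Ph)[3,3'-tBu2-5,5',6,6'-Me4-biphenyl-2,2'-diolate] (10 mol %; enantiomer matched to the required C10 configuration), C6H6 (0.02 M), 22 → 50 °C, N2, vented to remove C2H4
Reagents that add atoms: none
Why: The molybdenum alkylidene exchanges reversibly with either C10 vinyl group to give a C9 alkylidene, which adds across CH2=C8(OTBS) through a metallacyclobutane with C9 bound to C8, and cycloreversion releases the C8=C9 enol ether and Mo=CH2, which re-enters the cycle with loss of ethylene. The closest known reaction types are ring-closing metathesis onto 1,1-disubstituted silyl or alkyl enol ethers and catalytic desymmetrising ring-closing metathesis of trienes that creates all-carbon quaternary centres. The one ring formed, the six-membered carbocycle C5–C6–C7–C8–C9–C10, is closed at C8–C9 by intramolecular alkylidene/alkene [2+2] addition and retro-[2+2] cleavage. C10 is the only new stereocentre; it is fixed by which diastereotopic vinyl group enters the metallacycle, and because methyl and vinyl differ little in size the choice is handed to the chiral biphenolate pocket, acting in the matched sense with the C5–C7 triad (C5 isopropenyl and C6 silyloxy equatorial in the chair-like closure), so that the spectator vinyl ends trans to the C5 arm. Chemoselectivity is secured by the substrate, since vinyl/vinyl closure would give a cyclopropene, vinyl/isopropenyl a cyclobutene and isopropenyl/enol ether a tetrasubstituted cyclopentene, and because alkylidene exchange is faster than closure the two six-ring pathways compete under Curtin–Hammett conditions.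

Step 12
Reactants: 20 cyclic silyl enol ether
Product: 21 tert-butyl (5R,6S,7S,10R)-6-[(tert-butyldimethylsilyl)oxy]-8-oxo-13-norelema-1,3-dien-12-oate
Conditions: Bu4NF (1.05 equiv), AcOH (1.5 equiv), THF, −20 °C
Reagents that add atoms: none
Why: Fluoride-induced cleavage of the silyl enol ether releases the C8 enolate, which acetic acid protonates at C9, so C7 is never part of an enolate, and the hindered alkyl silyl ether at O6 reacts far more slowly.

Step 13
Reactants: 21 C8 ketone
Product: 22 tert-butyl (5R,6S,7R,8R,10R)-6-[(tert-butyldimethylsilyl)oxy]-8-hydroxy-13-norelema-1,3-dien-12-oate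
Conditions: SmI2 (2.5 equiv), H2O (25 equiv), THF, 0 °C; pH 7 buffer; used crude
Reagents that add atoms: none
Why: Single-electron ketyl reduction with SmI2–H2O should give the more stable equatorial C8 alcohol (cis to the axial C7 arm), because the axial epimer would place O8 syn-axial to C14; the near-neutral medium spares C7, and the bulk of the tert-butyl ester holds back lactonisation.

Step 14
Reactants: 22 C8 alcohol
Product: 23 tert-butyl (5R,6S,7R,8R,10R)-6-[(tert-butyldimethylsilyl)oxy]-8-[(triethylsilyl)oxy]-13-norelema-1,3-dien-12-oate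
Conditions: TESOTf, 2,6-lutidine, CH2Cl2, −78 °C
Reagents that add atoms: triethylsilyl triflate, CC[Si](CC)(CC)OS(=O)(=O)C(F)(F)F
Why: Silyl ether formation masks O8 for the strong-base step and removes the risk of attack of O8 on C12; the triethylsilyl group can later be removed in the presence of the O6 group.

Step 15
Reactants: 23 bis-silyl ether
Product: 25 tert-butyl (5R,6S,7R,8R,10R)-6-[(tert-butyldimethylsilyl)oxy]-13-(dimethylamino)-8-[(triethylsilyl)oxy]elema-1,3-dien-12-oate (C11 epimers), via lithium enolate 24 (not isolated)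
Conditions: LiN(iPr)2, THF, −78 °C; CH2=NMe2+ I−, −78 → −20 °C
Reagents that add atoms: N,N-dimethylmethyleneiminium iodide, C=[N+](C)C.[I-]
Why: Ester enolate Mannich reaction at the only acidic position, C11; the new C11 centre is erased in the next step, so its configuration does not matter.

Step 16
Reactants: 25 Mannich base
Product: 27 tert-butyl (5R,6S,7R,8R,10R)-6-[(tert-butyldimethylsilyl)oxy]-8-[(triethylsilyl)oxy]elema-1,3,11(13)-trien-12-oate, via ammonium iodide 26 (not isolated)
Conditions: MeI, Et2O/MeOH, rt; then DBU, CH2Cl2, 0 °C → rt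
Reagents that add atoms: none
Why: N-methylation followed by Hofmann-type E1cB elimination of trimethylamine gives the C11=C13 acrylate under conditions too mild to move the double bond toward C7.

Step 17
Reactants: 27 acrylate
Product: 28 tert-butyl (5R,6S,7R,8R,10R)-6-[(tert-butyldimethylsilyl)oxy]-8-hydroxyelema-1,3,11(13)-trien-12-oate
Conditions: PPTS (cat.), MeOH/CH2Cl2, 0 °C
Reagents that add atoms: none
Why: Acid-catalysed methanolysis distinguishes triethylsilyl from tert-butyldimethylsilyl ethers by their large difference in solvolysis rate, and the acid is too weak to cleave the tert-butyl ester.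

Step 18
Reactants: 29 dimethyl (R)-malate
Product: 30 methyl (R)-3,4-dihydroxybutanoate
Conditions: BH3·SMe2 (1.05 equiv), NaBH4 (5 mol %), THF, 0 °C → rt; MeOH; used crude
Reagents that add atoms: none
Why: Hydroxyl-directed borane reduction delivers hydride through a five-membered boron chelate to the adjacent ester only; C3' comes from the chiral pool and is not touched.

Step 19
Reactants: 30 methyl (R)-3,4-dihydroxybutanoate
Product: 31 methyl (R)-3,4-bis[(tert-butyldimethylsilyl)oxy]butanoate
Conditions: TBSCl, imidazole, DMF, rt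
Reagents that add atoms: tert-butyldimethylsilyl chloride, CC(C)(C)[Si](C)(C)Cl
Why: Standard silyl ether formation blocks lactonisation and gives side-chain protecting groups that fall in the final fluoride step.

Step 20
Reactants: 31 bis-silyl ester
Product: 32 (R)-3,4-bis[(tert-butyldimethylsilyl)oxy]butanal
Conditions: iBu2AlH (1.05 equiv), CH2Cl2, −78 °C; then H2O
Reagents that add atoms: none
Why: Partial reduction of the ester stops at the aldehyde because the aluminium hemiacetal is stable at low temperature.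

Step 21
Reactants: 32 aldehyde
Product: 34 (R)-3,4-bis[(tert-butyldimethylsilyl)oxy]-2-methylidenebutanal, via Mannich base 33 (not isolated)
Conditions: CH2=NMe2+ I−, Et3N, CH2Cl2, rt
Reagents that add atoms: N,N-dimethylmethyleneiminium iodide, C=[N+](C)C.[I-]
Why: Aldehyde α-methylenation (Mannich addition, then loss of dimethylamine) needs only a tertiary amine base, so the β-silyloxy group is not expelled and C3' is not involved.

Step 22
Reactants: 34 enal
Product: 35 (R)-3,4-bis[(tert-butyldimethylsilyl)oxy]-2-methylidenebutanoic acid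
Conditions: NaClO2, NaH2PO4, 2-methylbut-2-ene, tBuOH/H2O, 0 °C → rt
Reagents that add atoms: sodium chlorite, [Na+].[O-]Cl=O
Why: Pinnick oxidation converts α-substituted enals to acrylic acids without touching the alkene or the silyl ethers.

Step 23
Reactants: 28 C8 alcohol; 35 side-chain acid
Product: 37 tert-butyl (5R,6S,7R,8R,10R)-8-({(3R)-3,4-bis[(tert-butyldimethylsilyl)oxy]-2-methylidenebutanoyl}oxy)-6-[(tert-butyldimethylsilyl)oxy]elema-1,3,11(13)-trien-12-oate, via mixed anhydride 36 (not isolated)
Conditions: 2,4,6-Cl3C6H2COCl, Et3N, toluene, rt; then 28, DMAP, toluene, rt → 40 °C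
Reagents that add atoms: none
Why: Yamaguchi esterification is suited to a hindered equatorial secondary alcohol, forms the ester at the acyl carbon so that C8 and C3' keep their configuration, and finds O8 as the only free hydroxyl.

Step 24
Reactants: 37 ester
Product: 38 tert-butyl (5S,6S,7R,8R,10R)-8-({(3R)-3,4-bis[(tert-butyldimethylsilyl)oxy]-2-methylidenebutanoyl}oxy)-6-[(tert-butyldimethylsilyl)oxy]-15-hydroxyelema-1,3,11(13)-trien-12-oate
Conditions: SeO2 (0.5 equiv), tBuOOH (3 equiv, decane), CH2Cl2, 0 °C → rt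
Reagents that add atoms: selenium dioxide, O=[Se]=O; tert-butyl hydroperoxide, CC(C)(C)OO
Why: Catalytic SeO2 allylic hydroxylation (ene reaction, then [2,3] shift) should pick the isopropenyl group, because it is the only electron-rich alkene with accessible allylic hydrogens (the vinyl group has none, both acrylates are deactivated, and C5–H is buried).

Step 25
Reactants: 38 allylic alcohol
Product: 40 (5S,6S,7R,8R,10R)-8-({(3R)-3,4-bis[(tert-butyldimethylsilyl)oxy]-2-methylidenebutanoyl}oxy)-6-[(tert-butyldimethylsilyl)oxy]-15-hydroxyelema-1,3,11(13)-trien-12-oic acid, via trimethylsilyl ester 39 (not isolated)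
Conditions: Me3SiOTf, 2,6-lutidine, CH2Cl2, 0 °C → rt; then aq. citric acid/THF, 0 °C
Reagents that add atoms: none
Why: Silyl-triflate-mediated tert-butyl ester cleavage (loss of isobutene) works under buffered conditions while O6 is still silylated, so the freed acid has no hydroxyl to lactonise with; the transient trimethylsilyl groups on O12 and O15 fall off on work-up.

Step 26
Reactants: 40 tris-silyl acid
Product: 41 (5S,6S,7S,8R,10R)-8-{[(3R)-3,4-dihydroxy-2-methylidenebutanoyl]oxy}-6,15-dihydroxyelema-1,3,11(13)-trien-12-oic acid (target)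
Conditions: HF·pyridine, pyridine, THF, 0 °C → rt; excess HF consumed with Me3SiOMe, evaporation below rt
Reagents that add atoms: none
Why: Global fluoride desilylation in a weakly acidic buffered medium avoids both base (which would let O4' displace O8 from the side-chain ester) and strong acid (which would close C12 onto O6).

**Compound list**
1 | (Z)-3-methylpent-2-en-4-yn-1-ol | OC/C=C(/C)C#C | starting material
2 | (Z)-3-methylpenta-2,4-dien-1-ol | OC/C=C(/C)C=C | intermediate
3 | 3-methylbut-3-enoic acid | C=C(C)CC(=O)O | starting material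
4 | (Z)-3-methylpenta-2,4-dien-1-yl 3-methylbut-3-enoate | C=C(C)CC(=O)OC/C=C(/C)C=C | intermediate
5 | boron ketene acetal: E(O) dienolate of 4 bound through O to the (4S,5S)-diazaborolidine | C=C(C)/C=C(/OB1N(S(=O)(=O)c2cc(C(F)(F)F)cc(C(F)(F)F)c2)[C@@H](c2ccccc2)[C@H](c2ccccc2)N1S(=O)(=O)c1cc(C(F)(F)F)cc(C(F)(F)F)c1)OC/C=C(/C)C=C | intermediate
6 | acyloxyborane of 7 with the (4S,5S)-diazaborolidine | C=CC(C)(C=C)[C@@H](C(C)=C)C(=O)OB1N(S(=O)(=O)c2cc(C(F)(F)F)cc(C(F)(F)F)c2)[C@@H](c2ccccc2)[C@H](c2ccccc2)N1S(=O)(=O)c1cc(C(F)(F)F)cc(C(F)(F)F)c1 | intermediate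
7 | (2R)-3-ethenyl-3-methyl-2-(prop-1-en-2-yl)pent-4-enoic acid | C=CC(C)(C=C)[C@@H](C(C)=C)C(=O)O | intermediate
8 | (2R)-3-ethenyl-3-methyl-2-(prop-1-en-2-yl)pent-4-en-1-ol | C=CC(C)(C=C)[C@@H](C(C)=C)CO | intermediate
9 | (2R)-3-ethenyl-3-methyl-2-(prop-1-en-2-yl)pent-4-enal | C=CC(C)(C=C)[C@@H](C(C)=C)C=O | intermediate
10 | 4-tert-butoxy-4-oxobutanoic acid | OC(=O)CCC(=O)OC(C)(C)C | starting material
11 | 2-methylpropane-2-thiol | CC(C)(C)S | starting material
12 | tert-butyl 4-(tert-butylsulfanyl)-4-oxobutanoate | CC(C)(C)SC(=O)CCC(=O)OC(C)(C)C | intermediate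
13 | dicyclohexylboron E(O) enolate of 12 | CC(C)(C)OC(=O)C/C=C(/OB(C1CCCCC1)C1CCCCC1)SC(C)(C)C | intermediate
14 | dicyclohexylboron aldolate of 15 | C=CC(C)(C=C)[C@@H](C(C)=C)[C@H](OB(C1CCCCC1)C1CCCCC1)[C@H](CC(=O)OC(C)(C)C)C(=O)SC(C)(C)C | intermediate
15 | anti, Felkin aldol adduct (5R,6S,7S) | C=CC(C)(C=C)[C@@H](C(C)=C)[C@H](O)[C@H](CC(=O)OC(C)(C)C)C(=O)SC(C)(C)C | intermediate
16 | O6-TBS ether of 15 | C=CC(C)(C=C)[C@@H](C(C)=C)[C@H](O[Si](C)(C)C(C)(C)C)[C@H](CC(=O)OC(C)(C)C)C(=O)SC(C)(C)C | intermediate
17 | methyl ketone (5R,6S,7S) | C=CC(C)(C=C)[C@@H](C(C)=C)[C@H](O[Si](C)(C)C(C)(C)C)[C@H](CC(=O)OC(C)(C)C)C(C)=O | intermediate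
18 | potassium enolate of 17 (methyl side) | C=CC(C)(C=C)[C@@H](C(C)=C)[C@H](O[Si](C)(C)C(C)(C)C)[C@H](CC(=O)OC(C)(C)C)C(=C)[O-].[K+] | intermediate
19 | acyclic silyl enol ether with methyl-divinyl C10 (5R,6S,7S), key-step precursor | C=CC(C)(C=C)[C@@H](C(C)=C)[C@H](O[Si](C)(C)C(C)(C)C)[C@H](CC(=O)OC(C)(C)C)C(=C)O[Si](C)(C)C(C)(C)C | intermediate
20 | cyclic silyl enol ether (5R,6S,7S,10R), key-step product | C=C[C@@]1(C)C=C(O[Si](C)(C)C(C)(C)C)[C@@H](CC(=O)OC(C)(C)C)[C@@H](O[Si](C)(C)C(C)(C)C)[C@@H]1C(C)=C | intermediate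
21 | C8 ketone (5R,6S,7S,10R) | C=C[C@@]1(C)CC(=O)[C@@H](CC(=O)OC(C)(C)C)[C@@H](O[Si](C)(C)C(C)(C)C)[C@@H]1C(C)=C | intermediate
22 | equatorial C8 alcohol (5R,6S,7R,8R,10R) | C=C[C@@]1(C)C[C@@H](O)[C@@H](CC(=O)OC(C)(C)C)[C@@H](O[Si](C)(C)C(C)(C)C)[C@@H]1C(C)=C | intermediate
23 | O8-TES ether of 22 | C=C[C@@]1(C)C[C@@H](O[Si](CC)(CC)CC)[C@@H](CC(=O)OC(C)(C)C)[C@@H](O[Si](C)(C)C(C)(C)C)[C@@H]1C(C)=C | intermediate
24 | lithium ester enolate of 23 | C=C[C@@]1(C)C[C@@H](O[Si](CC)(CC)CC)[C@@H](C=C([O-])OC(C)(C)C)[C@@H](O[Si](C)(C)C(C)(C)C)[C@@H]1C(C)=C.[Li+] | intermediate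
25 | C13 dimethylamino Mannich base (C11 epimers) | C=C[C@@]1(C)C[C@@H](O[Si](CC)(CC)CC)[C@@H](C(CN(C)C)C(=O)OC(C)(C)C)[C@@H](O[Si](C)(C)C(C)(C)C)[C@@H]1C(C)=C | intermediate
26 | trimethylammonium iodide of 25 | C=C[C@@]1(C)C[C@@H](O[Si](CC)(CC)CC)[C@@H](C(C[N+](C)(C)C)C(=O)OC(C)(C)C)[C@@H](O[Si](C)(C)C(C)(C)C)[C@@H]1C(C)=C.[I-] | intermediate
27 | C11=C13 acrylate, O8-TES, O6-TBS | C=C[C@@]1(C)C[C@@H](O[Si](CC)(CC)CC)[C@@H](C(=C)C(=O)OC(C)(C)C)[C@@H](O[Si](C)(C)C(C)(C)C)[C@@H]1C(C)=C | intermediate
28 | C8 alcohol with acrylate arm | C=C[C@@]1(C)C[C@@H](O)[C@@H](C(=C)C(=O)OC(C)(C)C)[C@@H](O[Si](C)(C)C(C)(C)C)[C@@H]1C(C)=C | intermediate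
29 | dimethyl (R)-malate | COC(=O)C[C@@H](O)C(=O)OC | starting material
30 | methyl (R)-3,4-dihydroxybutanoate | COC(=O)C[C@@H](O)CO | intermediate
31 | methyl (R)-3,4-bis[(tert-butyldimethylsilyl)oxy]butanoate | COC(=O)C[C@@H](O[Si](C)(C)C(C)(C)C)CO[Si](C)(C)C(C)(C)C | intermediate
32 | (R)-3,4-bis[(tert-butyldimethylsilyl)oxy]butanal | O=CC[C@@H](O[Si](C)(C)C(C)(C)C)CO[Si](C)(C)C(C)(C)C | intermediate
33 | α-(dimethylaminomethyl) aldehyde (C2' epimers) | O=CC(CN(C)C)[C@@H](O[Si](C)(C)C(C)(C)C)CO[Si](C)(C)C(C)(C)C | intermediate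
34 | (R)-3,4-bis[(tert-butyldimethylsilyl)oxy]-2-methylidenebutanal | O=CC(=C)[C@@H](O[Si](C)(C)C(C)(C)C)CO[Si](C)(C)C(C)(C)C | intermediate
35 | (R)-3,4-bis[(tert-butyldimethylsilyl)oxy]-2-methylidenebutanoic acid | OC(=O)C(=C)[C@@H](O[Si](C)(C)C(C)(C)C)CO[Si](C)(C)C(C)(C)C | intermediate
36 | mixed anhydride of 35 and 2,4,6-trichlorobenzoic acid | O=C(OC(=O)C(=C)[C@@H](O[Si](C)(C)C(C)(C)C)CO[Si](C)(C)C(C)(C)C)c1c(Cl)cc(Cl)cc1Cl | intermediate
37 | O8 ester, fully protected | C=C[C@@]1(C)C[C@@H](OC(=O)C(=C)[C@@H](O[Si](C)(C)C(C)(C)C)CO[Si](C)(C)C(C)(C)C)[C@@H](C(=C)C(=O)OC(C)(C)C)[C@@H](O[Si](C)(C)C(C)(C)C)[C@@H]1C(C)=C | intermediate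
38 | 15-hydroxy ester | C=C[C@@]1(C)C[C@@H](OC(=O)C(=C)[C@@H](O[Si](C)(C)C(C)(C)C)CO[Si](C)(C)C(C)(C)C)[C@@H](C(=C)C(=O)OC(C)(C)C)[C@@H](O[Si](C)(C)C(C)(C)C)[C@@H]1C(=C)CO | intermediate
39 | C12 trimethylsilyl ester, O15 trimethylsilyl ether | C=C[C@@]1(C)C[C@@H](OC(=O)C(=C)[C@@H](O[Si](C)(C)C(C)(C)C)CO[Si](C)(C)C(C)(C)C)[C@@H](C(=C)C(=O)O[Si](C)(C)C)[C@@H](O[Si](C)(C)C(C)(C)C)[C@@H]1C(=C)CO[Si](C)(C)C | intermediate
40 | C12 acid, O6, O3' and O4' still TBS | C=C[C@@]1(C)C[C@@H](OC(=O)C(=C)[C@@H](O[Si](C)(C)C(C)(C)C)CO[Si](C)(C)C(C)(C)C)[C@@H](C(=C)C(=O)O)[C@@H](O[Si](C)(C)C(C)(C)C)[C@@H]1C(=C)CO | intermediate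
41 | CNP0348657.1, (5S,6S,7S,8R,10R,3'R) | C=C[C@@]1(C)C[C@@H](OC(=O)C(=C)[C@@H](O)CO)[C@@H](C(=C)C(=O)O)[C@@H](O)[C@@H]1C(=C)CO | target

**Totals**
Total step count: 26.
Longest linear sequence: 20 steps (1–5, 7–17, 23–26).

**Steps most likely to fail**

1. Step 11.
What may go wrong: discrimination between the two diastereotopic vinyl groups may be too weak, because methyl and vinyl are nearly the same size. The closure onto the hindered enol ether next to the quaternary carbon may also stall while the catalyst decays.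
Fallback (sets out from 1 and 3, returns at 21):
 - The alkyne of 1 is kept as a stand-in for the spectator vinyl group. The two unsaturated groups on C10 then differ from the start, and C10 is fixed by the chair transition state of the Claisen step, not by a catalyst.
 - Double silylation of 1 (EtMgBr, Me3SiCl, THF) gives the O,C-bis(trimethylsilyl) enynol F1. Dilute citric acid removes its O-silyl group to leave (Z)-3-methyl-5-(trimethylsilyl)pent-2-en-4-yn-1-ol F2.
 - Steglich esterification with 3 gives the enynyl ester F3.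
 - The conditions of step 3 (E(O) enolate, Z alkene, chair) place the isopropenyl and silylethynyl groups anti across the new C5–C10 bond and give the acid F4, in which C10 is already stereogenic.
 - The conditions of steps 4, 5 and 7–10 lead through the alcohol F5, the aldehyde F6, the anti aldol adduct F7, its silyl ether F8 and the methyl ketone F9 to the silyl enol ether F10, which holds a single vinyl group.
 - Ring-closing metathesis then needs no group selection. It is run with the achiral second-generation Grubbs catalyst RuCl2(=CHPh)(PCy3)(H2IMes) in toluene at 80 °C, where the hindered silylalkyne stays out, and gives the cyclic silyl enol ether F11.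
 - Bu4NF/AcOH removes the enol and alkynyl silyl groups to give the ethynyl ketone F12. Partial hydrogenation over Pd/CaCO3 poisoned with Pb(OAc)2 gives 21.

2. Step 3.
What may go wrong: the Lewis acidic borane may ionise the pentadienyl ester, or the enolate geometry may erode. Either lowers the enantioselectivity on which the whole absolute configuration rests.
Fallback (sets out from 4, returns at 8):
 - A classical Ireland–Claisen rearrangement (LiN(iPr)2, Me3SiCl, THF, −78 °C → rt) gives the silyl ketene acetal F13.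
 - F13 rearranges to the trimethylsilyl ester F14, which is hydrolysed to the racemic acid F15. LiAlH4 then gives the racemic alcohol F16.
 - Esterification with (S)-O-methylmandelic acid (DCC, DMAP) gives the (2R) mandelate ester F17 and the (2S) mandelate ester F18. These are separated by chromatography or crystallisation.
 - LiOH in THF/H2O cleaves F17 to 8 and returns the resolving acid.

3. Step 13.
What may go wrong: hydrogen may be delivered to the wrong face of C8, since both faces are hindered (one by the axial C14, the other by the axial C7 arm). Enolisation toward C7 is a further risk while the ketone is exposed.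
Fallback (sets out from 21, returns at 22):
 - The bulky hydride LiBH(sBu)3 (THF, −78 °C) is used on purpose for equatorial attack and gives the axial 8-epi alcohol F19.
 - Mitsunobu inversion with chloroacetic acid (PPh3, DIAD, toluene) gives the equatorial chloroacetate F20.
 - Thiourea with NaHCO3 in EtOH removes the chloroacetyl group under near-neutral conditions and gives 22.

**Further compounds**
F1 | step 11 | (Z)-O,C-bis(trimethylsilyl) enynol | C[Si](C)(C)OC/C=C(/C)C#C[Si](C)(C)C
F2 | step 11 | (Z)-3-methyl-5-(trimethylsilyl)pent-2-en-4-yn-1-ol | OC/C=C(/C)C#C[Si](C)(C)C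
F3 | step 11 | (Z)-3-methyl-5-(trimethylsilyl)pent-2-en-4-yn-1-yl 3-methylbut-3-enoate | C=C(C)CC(=O)OC/C=C(/C)C#C[Si](C)(C)C
F4 | step 11 | Claisen acid with C10 bearing methyl, vinyl and silylethynyl | C[Si](C)(C)C#C[C@@](C)(C=C)[C@@H](C(C)=C)C(=O)O
F5 | step 11 | primary alcohol from F4 | C[Si](C)(C)C#C[C@@](C)(C=C)[C@@H](C(C)=C)CO
F6 | step 11 | aldehyde from F5 | C[Si](C)(C)C#C[C@@](C)(C=C)[C@@H](C(C)=C)C=O
F7 | step 11 | anti, Felkin aldol adduct of F6 and 12 | C[Si](C)(C)C#C[C@@](C)(C=C)[C@@H](C(C)=C)[C@H](O)[C@H](CC(=O)OC(C)(C)C)C(=O)SC(C)(C)C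
F8 | step 11 | O6-TBS ether of F7 | C[Si](C)(C)C#C[C@@](C)(C=C)[C@@H](C(C)=C)[C@H](O[Si](C)(C)C(C)(C)C)[C@H](CC(=O)OC(C)(C)C)C(=O)SC(C)(C)C
F9 | step 11 | methyl ketone from F8 | C[Si](C)(C)C#C[C@@](C)(C=C)[C@@H](C(C)=C)[C@H](O[Si](C)(C)C(C)(C)C)[C@H](CC(=O)OC(C)(C)C)C(C)=O
F10 | step 11 | silyl enol ether with one vinyl group | C[Si](C)(C)C#C[C@@](C)(C=C)[C@@H](C(C)=C)[C@H](O[Si](C)(C)C(C)(C)C)[C@H](CC(=O)OC(C)(C)C)C(=C)O[Si](C)(C)C(C)(C)C
F11 | step 11 | cyclic silyl enol ether with C10 silylethynyl | C[Si](C)(C)C#C[C@@]1(C)C=C(O[Si](C)(C)C(C)(C)C)[C@@H](CC(=O)OC(C)(C)C)[C@@H](O[Si](C)(C)C(C)(C)C)[C@@H]1C(C)=C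
F12 | step 11 | C10 ethynyl C8 ketone | C#C[C@@]1(C)CC(=O)[C@@H](CC(=O)OC(C)(C)C)[C@@H](O[Si](C)(C)C(C)(C)C)[C@@H]1C(C)=C
F13 | step 3 | trimethylsilyl ketene acetal of 4 | C=C(C)C=C(O[Si](C)(C)C)OC/C=C(/C)C=C
F14 | step 3 | racemic trimethylsilyl ester | C=CC(C)(C=C)C(C(C)=C)C(=O)O[Si](C)(C)C
F15 | step 3 | racemic acid | C=CC(C)(C=C)C(C(C)=C)C(=O)O
F16 | step 3 | racemic alcohol | C=CC(C)(C=C)C(C(C)=C)CO
F17 | step 3 | (S)-O-methylmandelate of the (2R) alcohol | C=CC(C)(C=C)[C@@H](C(C)=C)COC(=O)[C@@H](OC)c1ccccc1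
F18 | step 3 | (S)-O-methylmandelate of the (2S) alcohol | C=CC(C)(C=C)[C@H](C(C)=C)COC(=O)[C@@H](OC)c1ccccc1
F19 | step 13 | axial 8-epi alcohol | C=C[C@@]1(C)C[C@H](O)[C@@H](CC(=O)OC(C)(C)C)[C@@H](O[Si](C)(C)C(C)(C)C)[C@@H]1C(C)=C
F20 | step 13 | equatorial C8 chloroacetate | C=C[C@@]1(C)C[C@@H](OC(=O)CCl)[C@@H](CC(=O)OC(C)(C)C)[C@@H](O[Si](C)(C)C(C)(C)C)[C@@H]1C(C)=C
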